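In a one-step world the partner has a single exit, decomposition; this flask gives it two more, so the quantity to watch is the part of the partner that takes them.

left-handed substrate 0.073 M; partner 0.0803 M (in portions, 2); free catalyst 0.88 mM; right-handed substrate 0.073 M; time 10 h; the portions of partner follow each other after 30 min, the first at the start

    free catalyst + left-handed substrate ⇌ catalyst intermediate A (K1 = 60 L mol⁻¹, k1 = 520 L mol⁻¹ min⁻¹)
    partner → decomposed reagent (k2 = 0.025 min⁻¹)
    free catalyst + right-handed substrate ⇌ catalyst intermediate B (K3 = 24 L mol⁻¹, k3 = 1900 L mol⁻¹ min⁻¹)
    partner + catalyst intermediate B → free catalyst + right-handed product (k4 = 11 L mol⁻¹ min⁻¹)
    partner + catalyst intermediate A → free catalyst + left-handed product (k5 = 24 L mol⁻¹ min⁻¹)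
    free catalyst ⇌ dormant form (K6 = 0.89, k6 = 0.062 min⁻¹)

* at 10 h, what has stopped the reaction, if anything has (no working catalyst is left / all of the left-handed substrate has reacted / it is still moving / forward and back rates have come level / the partner has run out first)
* left-handed product at 10 h, in percent of the left-handed substrate and right-handed substrate together charged
* right-handed substrate at 10 h, in percent of the left-handed substrate and right-handed substrate together charged

- free catalyst is single-handed; left-handed substrate and right-handed substrate are mirror images of each other, charged as a racemate, each of them at the stated concentration
- the reaction counts as stopped when no species that holds the left-handed substrate and right-handed substrate together changes by six tenths of a point or more over the second half of the time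
- run time (flask): 10 h

The reckoning by hand starts from the catalyst. Against free catalyst as 1, the starting weights are 4.4 for catalyst intermediate A, 1.8 for catalyst intermediate B and 0.89 for the dormant form, which sum to 8.02. Equilibrium weights are usable at the start because the forward binding half-life of left-handed substrate, 1.5 min, and the relaxation of the dormant form, 0.0877 h, are both shorter than the partner's decomposition half-life of 27.7 min.

The exits of the partner are listed below, each with its pseudo-first-order rate constant at the starting weights and its log10 relative to decomposition:

- decomposition: 0.025 min⁻¹, 0
- through catalyst intermediate A: 0.0115 min⁻¹, −0.336
- through catalyst intermediate B: 0.00211 min⁻¹, −1.07

Decomposition stands highest, with the row for catalyst intermediate A next. The two catalyst rows differ by 0.734 in log10, so at the starting weights left-handed product forms 5.45 times as fast as right-handed product. Each exit is first order in c(partner), so at fixed catalyst weights their ratios do not depend on c(partner).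

The catalyst rows, taken over the sum of the rows, give 0.353: this is the capture share, the part of the partner that ends in product and not in decomposed reagent, reckoned at the starting weights. With the weights held at their start, the charge gives 16.4% left-handed product and 3.01% right-handed product, which leaves right-handed substrate near 47.0%, not counting what sits in catalyst intermediate B. Over the time after the last portion, the exits at these weights lower that portion's log10 by 9.57, so the reckoning has the partner run out first.

The forecast says the partner has run out first, with 15.6% and 46.7%, holding that “roughly a third of it ends up in product”. The reckoning here gives more left-handed product than the forecast.

The simulation gives the partner has run out first, with 15.3% and 46.4%. At 10.0 h, this flask has 0% of its partner, the limiting reagent, and holds 0.0529 M of decomposed reagent. The capture share, reckoned at the starting weights, puts 0.0519 M there. In a neighbour flask charged with 0.20 M of partner, the same share, carried over unchanged, puts 0.129 M in decomposed reagent, and that flask holds 0.137 M at 10.0 h.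

(The numbers of this flask are assumed, and the outcome is calculated.)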